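**Assumption:** the target has no stereocentre and is achiral, so the compound itself is the "single enantiomer" and no stereocontrol is needed.

**Retrosynthetic overview**
1. Target ⇒ the two aryl C–O bonds ortho to the ketones (the third phenolic oxygen of each ring) are made last, by a twofold ketone-directed C–H oxygenation of a bis-ketone diarylmethane that carries only two OH groups per ring.
2. That diarylmethane ⇒ ArCH2–Ar' bond: ortho-quinone methide from the Mannich base of the butanoyl monomer, trapped by the propanoyl monomer.
3. The two monomers ⇒ Nencki C-acylation of bulk 2-methylresorcinol with butanoic acid and with propanoic acid.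
4. No ring is formed: both benzene rings are bought as 2-methylresorcinol.

**Route**

Step 1
Reactants: 1 2-methylbenzene-1,3-diol (2-methylresorcinol); 2 butanoic acid
Product: 3 1-(2,4-dihydroxy-3-methylphenyl)butan-1-one
Conditions: ZnCl2 (1.5 equiv), neat 2 (5 equiv), 140 °C, 2 h; then aq. HCl
Reagents that add atoms: none
Why: Nencki-type Friedel–Crafts acylation places the acyl group on the only carbon that is ortho to one OH and para to the other, and the deactivated product ketone resists a second acylation.

Step 2
Reactants: 1 2-methylbenzene-1,3-diol (2-methylresorcinol); 4 propanoic acid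
Product: 5 1-(2,4-dihydroxy-3-methylphenyl)propan-1-one
Conditions: ZnCl2 (1.5 equiv), neat 4 (5 equiv), 135 °C, 2 h; then aq. HCl
Reagents that add atoms: none
Why: the same Nencki-type Friedel–Crafts acylation, with the same regiocontrol as in step 1.

Step 3
Reactants: 3 1-(2,4-dihydroxy-3-methylphenyl)butan-1-one; 5 1-(2,4-dihydroxy-3-methylphenyl)propan-1-one; 6 N,N,N',N'-tetramethylmethanediamine
Product: 9 1-[5-[(2,4-dihydroxy-3-methyl-5-propanoylphenyl)methyl]-2,4-dihydroxy-3-methylphenyl]butan-1-one, via Mannich base 7 (not isolated), via ortho-quinone methide 8 (not isolated)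
Conditions: 6 (1.1 equiv), 1,4-dioxane, 80 °C, 3 h; evaporate volatiles; then 5 (2.0 equiv), toluene, 110 °C, N2 sweep, 16 h
Reagents that add atoms: none
Why: a phenolic Mannich reaction at the only activated C–H of 3 gives 7, whose acidic 4-OH (para to the ketone) drives thermal loss of dimethylamine to quinone methide 8, and 5, added only after excess 6 has been evaporated, traps 8 at its single activated carbon in a Friedel–Crafts-type conjugate addition, so only the mixed dimer forms.

Step 4
Reactants: 9 1-[5-[(2,4-dihydroxy-3-methyl-5-propanoylphenyl)methyl]-2,4-dihydroxy-3-methylphenyl]butan-1-one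
Product: 12 1-[3-[(2,4,6-trihydroxy-3-methyl-5-propanoylphenyl)methyl]-2,4,6-trihydroxy-5-methylphenyl]butan-1-one, via tetrakis(trifluoroacetate) 10 (not isolated), via hexakis(trifluoroacetate) 11 (not isolated)
Conditions: TFA/TFAA (3:1), rt, 1 h; then Pd(OAc)2 (20 mol%), K2S2O8 (5 equiv), 60 °C, 16 h; filter, evaporate; then THF/H2O (4:1), rt, 2 h
Reagents that add atoms: trifluoroacetic acid, OC(=O)C(F)(F)F (supplies the oxygen of each new aryl C–O bond); trifluoroacetic anhydride, O=C(OC(=O)C(F)(F)F)C(F)(F)F (its trifluoroacetyl groups stay only in 10 and 11)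
Why: Proposed new method: a twofold ketone-directed ortho C–H oxygenation of a polyphenolic ortho-hydroxyaryl ketone masked in the flask, in which TFAA first converts all four phenols into trifluoroacetates (10), breaking the OH···O=C chelate so each carbonyl can turn to its only ortho C–H and making the rings too electron-poor for quinoid oxidation or acid cleavage of the ArCH2Ar bridge, after which divalent palladium cyclopalladates that C–H through the ketone oxygen, K2S2O8 oxidises the palladacycle to tetravalent palladium, C–O reductive elimination of trifluoroacetate forms the two new aryl C–O bonds (11) and mild hydrolysis frees all six phenols; the closest known reaction type is the Pd(OAc)2-catalysed ketone-directed ortho-hydroxylation of simple aryl ketones in TFA/TFAA, which has not been shown for a second ortho oxygen beside an existing one, for free polyphenols or for two rings at once.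

**Compound list**

1 | 2-methylbenzene-1,3-diol (2-methylresorcinol) | Cc1c(O)cccc1O | starting material
2 | butanoic acid | CCCC(=O)O | starting material
3 | 1-(2,4-dihydroxy-3-methylphenyl)butan-1-one | CCCC(=O)c1ccc(O)c(C)c1O | intermediate
4 | propanoic acid | CCC(=O)O | starting material
5 | 1-(2,4-dihydroxy-3-methylphenyl)propan-1-one | CCC(=O)c1ccc(O)c(C)c1O | intermediate
6 | N,N,N',N'-tetramethylmethanediamine | CN(C)CN(C)C | starting material
7 | 1-[5-[(dimethylamino)methyl]-2,4-dihydroxy-3-methylphenyl]butan-1-one (Mannich base, not isolated) | CCCC(=O)c1cc(CN(C)C)c(O)c(C)c1O | intermediate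
8 | 4-butanoyl-3-hydroxy-2-methyl-6-methylidenecyclohexa-2,4-dien-1-one (ortho-quinone methide, not isolated) | CCCC(=O)C1=CC(=C)C(=O)C(C)=C1O | intermediate
9 | 1-[5-[(2,4-dihydroxy-3-methyl-5-propanoylphenyl)methyl]-2,4-dihydroxy-3-methylphenyl]butan-1-one | CCCC(=O)c1cc(Cc2cc(C(=O)CC)c(O)c(C)c2O)c(O)c(C)c1O | intermediate
10 | tetrakis(trifluoroacetate) of 9, all four phenolic OH as OC(=O)CF3 (not isolated) | CCCC(=O)c1cc(Cc2cc(C(=O)CC)c(OC(=O)C(F)(F)F)c(C)c2OC(=O)C(F)(F)F)c(OC(=O)C(F)(F)F)c(C)c1OC(=O)C(F)(F)F | intermediate
11 | hexakis(trifluoroacetate) of 12, all six phenolic oxygens as OC(=O)CF3 (not isolated) | CCCC(=O)c1c(OC(=O)C(F)(F)F)c(Cc2c(OC(=O)C(F)(F)F)c(C(=O)CC)c(OC(=O)C(F)(F)F)c(C)c2OC(=O)C(F)(F)F)c(OC(=O)C(F)(F)F)c(C)c1OC(=O)C(F)(F)F | intermediate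
12 | 1-[3-[(2,4,6-trihydroxy-3-methyl-5-propanoylphenyl)methyl]-2,4,6-trihydroxy-5-methylphenyl]butan-1-one (CNP0208000.0, achiral) | CCCC(=O)c1c(O)c(C)c(O)c(Cc2c(O)c(C)c(O)c(C(=O)CC)c2O)c1O | target

**Total step count:** 4 (steps 1 and 2 are parallel).
**Longest linear sequence:** 3 steps (1 → 3 → 9 → 12).

**Steps most likely to fail**

Step 4 (the proposed new step). The masked ketone is twisted by its ortho trifluoroacetoxy group, the C–H to be cleaved is flanked by the benzylic bridge, and bridge oxidation or condensation of the ketone with TFAA to a trifluoromethylchromone could compete. The fallback uses known chemistry only; it sets out from acids 2 and 4 and comes back to the route at 12, buying the third oxygen instead of making it. Commercial 2-methylbenzene-1,3,5-triol (Cc1c(O)cc(O)cc1O) is C-acylated with 2 (BF3·OEt2, 80 °C) to 1-(2,4,6-trihydroxy-3-methylphenyl)butan-1-one F1 and, separately, with 4 to 1-(2,4,6-trihydroxy-3-methylphenyl)propan-1-one F2. F1 is then aminomethylated with 6 to 1-[3-[(dimethylamino)methyl]-2,4,6-trihydroxy-5-methylphenyl]butan-1-one F3, and F3 is heated with excess F2 in dioxane at 100 °C to give 12 with loss of dimethylamine.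

Step 3. Thermal loss of dimethylamine may be sluggish, and retro-Mannich transfer of the methylene unit could give some symmetric dimers. The fallback sets out from 3 and comes back at 9, replacing the amine-based quinone methide precursor by a boron-templated one. Ketone 3 is ortho-hydroxymethylated with paraformaldehyde and phenylboronic acid (cat. propanoic acid, toluene, Dean–Stark) to the isolable 1-(7-hydroxy-8-methyl-2-phenyl-4H-1,3,2-benzodioxaborin-6-yl)butan-1-one F4. F4 is then opened with cat. TsOH in the presence of 5 (toluene, 90 °C) and gives 9 and phenylboronic acid after aqueous work-up.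

Step 1 (step 2 is the same chemistry). At 140 °C, O-acylation, some 4,6-diacylation and tar can lower the yield. The fallback sets out from 1 and comes back at 3, using a nitrile instead of the acid (Houben–Hoesch). Compound 1 and butanenitrile (CCCC#N) with ZnCl2 and HCl gas in Et2O at 0 °C precipitate 1-(2,4-dihydroxy-3-methylphenyl)butan-1-iminium chloride F5, which is hydrolysed in boiling water to 3.

**Further compounds**

F1 | step 4 | 1-(2,4,6-trihydroxy-3-methylphenyl)butan-1-one | CCCC(=O)c1c(O)cc(O)c(C)c1O
F2 | step 4 | 1-(2,4,6-trihydroxy-3-methylphenyl)propan-1-one | CCC(=O)c1c(O)cc(O)c(C)c1O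
F3 | step 4 | 1-[3-[(dimethylamino)methyl]-2,4,6-trihydroxy-5-methylphenyl]butan-1-one | CCCC(=O)c1c(O)c(C)c(O)c(CN(C)C)c1O
F4 | step 3 | 1-(7-hydroxy-8-methyl-2-phenyl-4H-1,3,2-benzodioxaborin-6-yl)butan-1-one | CCCC(=O)c1cc2COB(c3ccccc3)Oc2c(C)c1O
F5 | step 1 | 1-(2,4-dihydroxy-3-methylphenyl)butan-1-iminium chloride | CCCC(=[NH2+])c1ccc(O)c(C)c1O.[Cl-]
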